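**Retrosynthetic overview**
1. The C7–O lactone bond and C6–Cl are made together, late, by a palladium-catalysed chlorolactonization of a ten-membered cyclic 5,6-allenoic acid (C19 acid onto C7); the butanolide is the last ring formed.
2. The ten-membered ring comes from a six-membered "ring B" (C1, C2, C7, C8, C9, C10) by anionic alkynyl oxy-Cope ring expansion; ring B is closed by intramolecular allenylindium addition to a C2 vinyl ketone.
3. Ring A with C1, C10, C11 and C12 comes from an endo Diels–Alder reaction of 3-methyl-2-pyrone with a (Z)-but-2-enoyl ketone; the bridging lactone masks the C2 acyl group and O12.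
4. C8 and C17 come from (S)-malate: Fráter–Seebach methylation, then acylation of the derived dioxolanone enolate.
5. Order of ring formation: ring A (lactone-bridged) → temporary propargylic butanolide → temporary ring B → ten-membered ring → final butanolide.

Assumption: briarane numbering (C1–C20) is used for locants; 3-methyl-2H-pyran-2-one and but-2-ynoyl chloride are taken as purchasable. The SMILES strings are definitive for configuration. None of this has been run; the selectivities given are predictions.

**Route**

Step 1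
Reactants: 1 diisopropyl (S)-malate
Product: 2 diisopropyl (2S,3R)-2-hydroxy-3-methylbutanedioate
Conditions: LiN(i-Pr)2 (2.2 equiv), THF, −78 to −20 °C; MeI, −78 °C
Reagents that add atoms: iodomethane, CI
Why: Fráter–Seebach alkylation: the chelated alkoxide–enolate dianion is methylated anti to the C2 oxygen, which sets C17 (dr about 9:1).

Step 2
Reactants: 2 diisopropyl (2S,3R)-2-hydroxy-3-methylbutanedioate
Product: 3 (2S,3R)-2-hydroxy-3-methyl-4-oxo-4-(propan-2-yloxy)butanoic acid
Conditions: KOH (1.0 equiv), i-PrOH/H2O, 0 °C; then 1 M HCl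
Reagents that add atoms: potassium hydroxide, [K+].[OH-]
Why: Selective saponification: the ester next to the free hydroxyl hydrolyses faster than the α-branched C19 ester.

Step 3
Reactants: 3 (2S,3R)-2-hydroxy-3-methyl-4-oxo-4-(propan-2-yloxy)butanoic acid
Product: 4 propan-2-yl (2R)-2-[(2S,4S)-2-tert-butyl-5-oxo-1,3-dioxolan-4-yl]propanoate (cis-dioxolanone)
Conditions: t-BuCHO (2 equiv), TsOH (cat.), H2SO4 (cat.), pentane, reflux, Dean–Stark
Reagents that add atoms: pivalaldehyde, CC(C)(C)C=O
Why: Acid-catalysed acetalization gives the cis dioxolanone under thermodynamic control and stores the C8 configuration in the acetal centre (Seebach self-regeneration of stereocentres).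

Step 4
Reactants: 4 cis-dioxolanone ester; 5 but-2-ynoyl chloride
Product: 6 propan-2-yl (2R)-2-[(2S,4R)-4-(but-2-ynoyl)-2-tert-butyl-5-oxo-1,3-dioxolan-4-yl]propanoate
Conditions: LiN(SiMe3)2 (1.05 equiv), THF, −78 °C; then 5, −78 °C
Reagents that add atoms: none
Why: Claisen-type C-acylation of the dioxolanone lithium enolate anti to the tert-butyl group forms the C8–C9 bond and the C8 quaternary centre with net retention (8R of the target).

Step 5
Reactants: 6 ynone dioxolanone
Product: 7 the (Z)-but-2-enoyl analogue of 6 (same stereocentres)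
Conditions: H2 (1 atm), Pd/CaCO3/Pb(OAc)2, quinoline, EtOAc, 0 °C
Reagents that add atoms: none
Why: Lindlar semihydrogenation gives the (Z)-enone needed for the cis C10/C11 relationship.

Step 6
Reactants: 7 (Z)-enone dioxolanone; 8 3-methyl-2H-pyran-2-one
Product: 9 endo Diels–Alder adduct, a 4,6-dimethyl-2-oxabicyclo[2.2.2]oct-7-en-3-one whose 5-endo carbonyl (C9) is bound to the dioxolanone C8 (C1, C10, C11, C12 as in the target)
Conditions: 8 (3 equiv), CH2Cl2, 13 kbar, 25 °C, 72 h
Reagents that add atoms: none
Why: Normal-demand Diels–Alder reaction of the 2-pyrone: its methyl-bearing C3 bonds to the enone α-carbon, the acyl group is endo, and the diene is expected to add to the enone face away from the C17 side chain, which sets C1, C10, C11 and C12 in one step.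

Step 7
Reactants: 9 Diels–Alder adduct
Product: 10 the (9S)-alcohol of 9
Conditions: LiBH(s-Bu)3 (1.2 equiv), THF, −78 °C; aq. NH4Cl
Reagents that add atoms: none
Why: Hydride reduction of the C9 ketone in the Felkin–Anh sense with respect to C10, anti to the C17 side chain in the dipole-minimised acyl-dioxolanone rotamer, gives 9S.

Step 8
Reactants: 10 (9S)-alcohol
Product: 11 the 9-O-tert-butyldimethylsilyl ether of 10
Conditions: TBSOTf (1.5 equiv), 2,6-lutidine, CH2Cl2, −40 to 0 °C
Reagents that add atoms: tert-butyldimethylsilyl trifluoromethanesulfonate, CC(C)(C)[Si](C)(C)OS(=O)(=O)C(F)(F)F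
Why: Silylation of the hindered secondary alcohol blocks retro-aldol cleavage and keeps O9 out of the later lactonizations.

Step 9
Reactants: 11 silyl ether
Product: 12 α-hydroxy ynone (C8–OH free, C7 as but-2-ynoyl ketone; bridged lactone and isopropyl ester intact)
Conditions: MeC≡CMgBr (1.3 equiv), THF, −78 °C; aq. NH4Cl at −78 °C
Reagents that add atoms: prop-1-ynylmagnesium bromide, CC#C[Mg]Br
Why: Nucleophilic acyl substitution at the acetal-activated dioxolanone carbonyl, the most electrophilic acyl group present; the hemiketal collapses on work-up to release pivalaldehyde and the C8 tertiary alcohol.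

Step 10
Reactants: 12 α-hydroxy ynone
Product: 13 propargylic diol (C7 carbinol as an epimer mixture, C8–OH)
Conditions: NaBH4, CeCl3·7H2O, MeOH, −78 °C
Reagents that add atoms: none
Why: Luche 1,2-reduction of the ynone; the C7 configuration does not matter because C7 is planarised in step 13.

Step 11
Reactants: 13 propargylic diol
Product: 14 C2 vinyl ketone with free C12–OH (bridged lactone opened)
Conditions: CH2=CHMgBr (3.5 equiv), THF, −78 to −40 °C; aq. NH4Cl
Reagents that add atoms: vinylmagnesium bromide, C=C[Mg]Br
Why: Single Grignard addition to the strained bicyclic lactone (the magnesium hemiketal persists until quench) while the α-branched isopropyl ester is spared, unveiling the C2 vinyl ketone and O12.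

Step 12
Reactants: 14 vinyl ketone
Product: 15 propargylic butanolide (C7–O–C19 lactone; C7 epimer mixture) carrying the C2 vinyl ketone
Conditions: CSA (0.2 equiv), PhMe, 70 °C
Reagents that add atoms: none
Why: Acid-catalysed lactonization; only O7 can close a five-membered ring on C19 (O9 is silylated, O8 would give a β-lactone), and this turns the C7 oxygen into a propargylic leaving group.

Step 13
Reactants: 15 propargylic butanolide
Product: 16 ring B carbinol acid (trans-fused bicycle; C2 tertiary alcohol with vinyl, C7 prop-1-ynyl, C19 acid free)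
Conditions: Pd(dppf)Cl2 (5 mol %), InI (1.5 equiv), THF/HMPA 4:1, 25 °C; aq. HCl work-up
Reagents that add atoms: none
Why: Barbier-type propargylation: zerovalent palladium ionises the propargylic carboxylate, transmetalation with monovalent indium gives an allenylindium, and this adds intramolecularly to the ketone through a chair six-ring transition state with vinyl and propynyl equatorial; C2 and C7 are not carried into the target.

Step 14
Reactants: 16 ring B carbinol acid
Product: 17 ten-membered cyclic allene keto acid (C2 ketone, C5=C6=C7 allene, C8–OH, C9–OTBS, C12–OH)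
Conditions: KH (6 equiv), 18-crown-6, THF, 0 to 50 °C; then aq. HCl (pH 3), 0 °C
Reagents that add atoms: none
Why: Anionic oxy-Cope rearrangement of the 3-oxido-1,5-enyne forms C4–C5 and cleaves C2–C7, expanding ring B to the ten-membered ring, driven by enolate formation; the allene axis is fixed by C7 but is not needed later.

Step 15
Reactants: 17 cyclic allene keto acid
Product: 18 (5E)-6-chloro-7,19-butanolide with C2 ketone (7R)
Conditions: Pd(OAc)2 (5 mol %), LiCl (4 equiv), 1,4-benzoquinone (1.2 equiv), AcOH/THF 1:4, 25 °C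
Reagents that add atoms: lithium chloride, [Li+].[Cl-]
Why: Proposed new method: stereoconvergent chlorolactonization of a medium-ring endocyclic allene — chloride adds to the central carbon of the allene bound to divalent palladium (a reversible chloropalladation, the process known to epimerise allene axes), the resulting (2-chloro-π-allyl)palladium is closed 5-exo by the C19 carboxylate at C7 anti to palladium, and benzoquinone reoxidises zerovalent palladium; the ring keeps C4 and C7 cis so the (5E)-chloroalkene forms, and 7R is expected because only the trans-fused butanolide (C6 and C9 trans) is reachable by the tether; the closest known reactions are the palladium/lithium halide 1,2-oxidation of acyclic allenic acids and the halolactonization of 4,5-allenoic acids.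

Step 16
Reactants: 18 chlorolactone ketone
Product: 19 the (2S)-alcohol of 18
Conditions: (R)-2-methyl-CBS-oxazaborolidine (0.5 equiv), catecholborane (3 equiv), PhMe, −78 to −40 °C
Reagents that add atoms: none
Why: CBS reduction under reagent control (quaternary C1 as the large group, C3 methylene as the small group) gives 2S.

Step 17
Reactants: 19 (2S)-alcohol
Product: 20 2,12-di-O-acetyl-9-O-TBS compound
Conditions: Ac2O, DMAP, pyridine, CH2Cl2, 25 °C
Reagents that add atoms: acetic anhydride, CC(=O)OC(C)=O
Why: Acetylation of the two secondary alcohols; the tertiary C8–OH and the silyl ether do not react.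

Step 18
Reactants: 20 bis-acetate silyl ether
Product: 21 target (CNP0296164.1)
Conditions: HF·pyridine, THF/pyridine, 0 to 25 °C
Reagents that add atoms: none
Why: Fluoride desilylation frees C9–OH only after C19 is locked in the 7,19-lactone, so the 9,19-lactone cannot form.

**Compound list**

1 | diisopropyl (S)-malate | CC(C)OC(=O)C[C@H](O)C(=O)OC(C)C | starting material
2 | diisopropyl (2S,3R)-2-hydroxy-3-methylbutanedioate | CC(C)OC(=O)[C@H](C)[C@H](O)C(=O)OC(C)C | intermediate
3 | (2S,3R)-2-hydroxy-3-methyl-4-oxo-4-(propan-2-yloxy)butanoic acid | CC(C)OC(=O)[C@H](C)[C@H](O)C(=O)O | intermediate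
4 | propan-2-yl (2R)-2-[(2S,4S)-2-tert-butyl-5-oxo-1,3-dioxolan-4-yl]propanoate | CC(C)OC(=O)[C@H](C)[C@@H]1O[C@H](C(C)(C)C)OC1=O | intermediate
5 | but-2-ynoyl chloride | CC#CC(=O)Cl | starting material
6 | propan-2-yl (2R)-2-[(2S,4R)-4-(but-2-ynoyl)-2-tert-butyl-5-oxo-1,3-dioxolan-4-yl]propanoate | CC(C)OC(=O)[C@H](C)[C@]1(C(=O)C#CC)O[C@H](C(C)(C)C)OC1=O | intermediate
7 | (Z)-but-2-enoyl analogue of 6 | CC(C)OC(=O)[C@H](C)[C@]1(C(=O)/C=C\C)O[C@H](C(C)(C)C)OC1=O | intermediate
8 | 3-methyl-2H-pyran-2-one | CC1=CC=COC1=O | starting material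
9 | endo Diels–Alder adduct (bridged lactone, C9 ketone) | CC(C)OC(=O)[C@H](C)[C@]1(C(=O)[C@H]2[C@@H](C)[C@H]3C=C[C@]2(C)C(=O)O3)O[C@H](C(C)(C)C)OC1=O | intermediate
10 | (9S)-alcohol of 9 | CC(C)OC(=O)[C@H](C)[C@]1([C@@H](O)[C@H]2[C@@H](C)[C@H]3C=C[C@]2(C)C(=O)O3)O[C@H](C(C)(C)C)OC1=O | intermediate
11 | 9-O-TBS ether of 10 | CC(C)OC(=O)[C@H](C)[C@]1([C@@H](O[Si](C)(C)C(C)(C)C)[C@H]2[C@@H](C)[C@H]3C=C[C@]2(C)C(=O)O3)O[C@H](C(C)(C)C)OC1=O | intermediate
12 | α-hydroxy ynone | CC(C)OC(=O)[C@H](C)[C@](O)(C(=O)C#CC)[C@@H](O[Si](C)(C)C(C)(C)C)[C@H]1[C@@H](C)[C@H]2C=C[C@]1(C)C(=O)O2 | intermediate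
13 | propargylic diol (C7 epimers) | CC(C)OC(=O)[C@H](C)[C@](O)(C(O)C#CC)[C@@H](O[Si](C)(C)C(C)(C)C)[C@H]1[C@@H](C)[C@H]2C=C[C@]1(C)C(=O)O2 | intermediate
14 | C2 vinyl ketone triol ester (C7 epimers) | CC(C)OC(=O)[C@H](C)[C@](O)(C(O)C#CC)[C@@H](O[Si](C)(C)C(C)(C)C)[C@H]1[C@@H](C)[C@H](O)C=C[C@]1(C)C(=O)C=C | intermediate
15 | propargylic 7,19-butanolide vinyl ketone (C7 epimers) | CC#CC1OC(=O)[C@H](C)[C@@]1(O)[C@@H](O[Si](C)(C)C(C)(C)C)[C@H]1[C@@H](C)[C@H](O)C=C[C@]1(C)C(=O)C=C | intermediate
16 | ring B carbinol acid | C=C[C@@]1(O)[C@H](C#CC)[C@@](O)([C@@H](C)C(=O)O)[C@@H](O[Si](C)(C)C(C)(C)C)[C@H]2[C@@H](C)[C@H](O)C=C[C@@]21C | intermediate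
17 | ten-membered cyclic allene keto acid (allene axis as formed, not needed later) | O=C1CCC(C)=C=C[C@@](O)([C@@H](C)C(=O)O)[C@@H](O[Si](C)(C)C(C)(C)C)[C@H]2[C@@H](C)[C@H](O)C=C[C@@]21C | intermediate
18 | (5E,7R)-6-chloro-7,19-butanolide C2 ketone | O=C1CC/C(C)=C(/Cl)[C@@H]2OC(=O)[C@H](C)[C@@]2(O)[C@@H](O[Si](C)(C)C(C)(C)C)[C@H]2[C@@H](C)[C@H](O)C=C[C@@]21C | intermediate
19 | (2S)-alcohol of 18 | O[C@H]1CC/C(C)=C(/Cl)[C@@H]2OC(=O)[C@H](C)[C@@]2(O)[C@@H](O[Si](C)(C)C(C)(C)C)[C@H]2[C@@H](C)[C@H](O)C=C[C@@]21C | intermediate
20 | 2,12-di-O-acetyl-9-O-TBS compound | CC(=O)O[C@H]1CC/C(C)=C(/Cl)[C@@H]2OC(=O)[C@H](C)[C@@]2(O)[C@@H](O[Si](C)(C)C(C)(C)C)[C@H]2[C@@H](C)[C@H](OC(C)=O)C=C[C@@]21C | intermediate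
21 | CNP0296164.1 | CC(=O)O[C@H]1CC/C(C)=C(/Cl)[C@@H]2OC(=O)[C@H](C)[C@@]2(O)[C@@H](O)[C@H]2[C@@H](C)[C@H](OC(C)=O)C=C[C@@]21C | target

**Step count**

Total steps: 18. Longest linear sequence: 18 (fully linear from 1).

**Three steps most likely to fail**

Step 15 (the proposed new chlorolactonization) may fail on the cyclic allene or give the C7 epimer. The fallback sets out from 17: iodine with NaHCO3 in MeCN, the established anti iodolactonization of 4,5-allenoic acids, gives the (5E)-6-iodo analogue of 18, iodolactone F1. Heating iodolactone F1 with CuCl in DMF (copper-mediated alkenyl iodide-to-chloride exchange) comes back to the route at 18.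

Step 6 (high-pressure Diels–Alder of the (Z)-enone) may suffer from Z/E isomerization or poor facial control by the dioxolanone. The fallback sets out from 8: a Diels–Alder reaction with (Z)-but-2-enoic acid under the same pressure, followed by resolution of the racemic endo adduct with 1-phenylethylamine of the appropriate hand, gives the bicyclic lactone acid F2. Oxalyl chloride turns it into the acid chloride F3, which C-acylates the lithium enolate of 4 under the step 4 conditions and comes back to the route at 9.

Step 13 (palladium/indium ring closure onto the hindered vinyl ketone) may stall at the allenylmetal stage or give conjugate addition. The fallback sets out from 15: copper-catalysed SN2′ borylation of the propargylic carboxylate (CuCl, Xantphos, B2pin2, NaOt-Bu, THF) gives the isolable allenyl pinacolboronate acid F4. Its intramolecular propargylboration of the ketone (catalytic CuOAc with a bisphosphine, or heat) comes back to the route at 16.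

**Further compounds**

F1 | step 15 | (5E,7R)-6-iodo analogue of 18 | O=C1CC/C(C)=C(/I)[C@@H]2OC(=O)[C@H](C)[C@@]2(O)[C@@H](O[Si](C)(C)C(C)(C)C)[C@H]2[C@@H](C)[C@H](O)C=C[C@@]21C
F2 | step 6 | 5-endo,6-endo-4,6-dimethyl-3-oxo-2-oxabicyclo[2.2.2]oct-7-ene-5-carboxylic acid (resolved) | OC(=O)[C@H]1[C@@H](C)[C@H]2C=C[C@]1(C)C(=O)O2
F3 | step 6 | acid chloride of F2 | ClC(=O)[C@H]1[C@@H](C)[C@H]2C=C[C@]1(C)C(=O)O2
F4 | step 13 | allenyl pinacolboronate acid from 15 | CC(B1OC(C)(C)C(C)(C)O1)=C=C[C@@](O)([C@@H](C)C(=O)O)[C@@H](O[Si](C)(C)C(C)(C)C)[C@H]1[C@@H](C)[C@H](O)C=C[C@]1(C)C(=O)C=C
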